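Whatever the flask does, the Q you charged, 0.00500 M, stays in the flask: it only moves among X.Q, Z.X.Q, free Q and G, each G counting twice. E comes out of Z.X.Q, so write c for the Z.X.Q standing; the E made per minute is 5.0 min⁻¹ times c, less the way back.

Z 1.0 M; X 1.30 equiv; Q 0.5 mol%; time 1.0 h

    Z + X.Q ⇌ Z.X.Q (K1 = 0.85 L mol⁻¹, k1 = 70 L mol⁻¹ min⁻¹)
    2 Z.X.Q ⇌ G, settled at all times (K2 = 220 L mol⁻¹)
    X + Q → X.Q (k3 = 23 L mol⁻¹ min⁻¹)
    Z.X.Q ⇌ Q + E (K4 = 2.2 M, k4 = 5.0 min⁻¹)

- percent here means Z units held: one G counts as two
- for a step with 2 of a species take k times the square, and two of it per event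
- the reaction counts as stopped when no species that holds the Z changes by six tenths of a point or more over the second half of the time
- run time (flask): 1.0 h

- why nothing more happens at 1.0 h, or that something still does (X has run out first / no working catalyst is left / it is still moving / forward and back rates have come level / all of Z has reacted)
- part of the Z gone at 1.0 h
- the E standing at 1.0 h, as a percentage of the Z charged

Build the flask up by hand. Take the main step first and let every Q sit as Z.X.Q: 1.0 h then gives 1.50 M of E, more than the 1.0 M of Z charged, so something holds it back.

Add the binding of Z to X.Q. Z.X.Q falls back at 82.4 min⁻¹, faster than the 5.0 min⁻¹ at which it goes on to E, so this step stays near balance: Z.X.Q stands at 0.85 L mol⁻¹ times Z times X.Q. At the charge 45.9% of the Q is then Z.X.Q, and the figure drops to 0.689 M.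

Add the rest. Free Q meets the 1.30 M of X at 29.9 min⁻¹, faster than the 5.0 min⁻¹ at which Z.X.Q releases it, so free Q stands at 0.167 of c. G, an off-cycle form, stands at 220 L mol⁻¹ times c squared. Sharing out the Q now gives c = 0.00163 M, and so 0.490 M of E.

That rate belongs to the charge, and Z and X run down. So replace the curve by its mean: take away half of that E, leaving 0.755 M of Z and 1.06 M of X, and share out again, which gives c = 0.00147 M. Q and E return 1.68 × 10⁻⁴ M min⁻¹, which leaves 0.00716 M min⁻¹: the mid-run rate, the net E per minute with every amount at its mid-run value. Over 1.0 h I get 43.0% of E. With 0.570 M of Z and 0.870 M of X remaining, I say the flask is still moving, with the Z gone above E by at most 0.5 mol%.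

The forecast says it is still moving, with 42.5% of Z gone and 42.3% of E, since “neither X nor Z has run out”. The simulation gives it is still moving, 42.6% and 42.4%.

So the flask's mean net rate is 0.00707 M min⁻¹ against the mid-run rate of 0.00716 M min⁻¹, and at 0.500 h E stands at 22.7%, a little over half of its figure at the asked time. Now take the neighbouring flask, with 0.60 M of Z and the same equivalents, loading and time. The reckoning at its charge gives 0.250 M of E. Mid-run that leaves 0.475 M of Z and 0.655 M of X, so c is 7.27 × 10⁻⁴ M. Its mid-run rate is 0.00357 M min⁻¹, which over 1.0 h makes 35.7% of its charge. The neighbouring flask stands at 35.1% of E.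

(The constants were set for the occasion; the rest is arithmetic.)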